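(The constants are those of an exercise, and the outcome is calculated.)

Two questions were put to me about one flask.

1. part of the solid electrophile that has reacted (what has only dissolved counts as not reacted) at 5.0 h
2. share of the unused nucleophile that is free and not bound as protonated nucleophile, at 5.0 h

solid electrophile 15 mM; free base 2.00 equiv; protonated nucleophile 0.950 equiv; time 5.0 h

    2 electrophile → homo dimer (k1 = 0.0132 M⁻¹ s⁻¹)
    acid set free + free base ⇌ salt of the base, settled at all times (K2 = 8.6 × 10⁵ M⁻¹)
    electrophile + nucleophile ⇌ acid set free + product (K3 = 1.2, k3 = 0.112 M⁻¹ s⁻¹)
    solid electrophile ⇌ electrophile, rate k4*(cs4 - [electrophile]) while solid is left; crystals form when [electrophile] > cs4 (cs4 = 2.0 mM, k4 = 6.63 × 10⁻⁴ s⁻¹)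
    nucleophile + acid set free ⇌ protonated nucleophile, settled at all times (K5 = 3610 M⁻¹)

- percentages count the solid electrophile that a species holds: one homo dimer counts as two
- for a step with 2 of a species take k times the square, and two of it per event
- solid, in amounts per volume of the solution: solid electrophile
- at the start none of the solid electrophile is in solution
- what has only dissolved of solid electrophile counts as not reacted
- run time (flask): 5.0 h

Free base and nucleophile compete for one acid. Both balances share one [acid], so [protonated nucleophile]/[nucleophile] equals [salt of the base]/[free base] times the equilibrium constant for nucleophile taking acid divided by that for free base taking acid, 0.00420, which I called the acid split.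

I began with two extreme flasks, counting all acid as salt. With no coupling, the salt is 14.2 mM and the free share is 99.6%. With every nucleophile coupled, each coupling frees one more acid, so the free base falls to 1.50 mM and the free share to 92.6%. The free share in the real flask had to lie between these.

To place it, I set dissolving equal to coupling, the quasi-steady state of dissolved electrophile. At the full nucleophile charge this gave 3.37 mM h⁻¹, a pace that, if held, would use up the nucleophile charge in 4.21 h, inside the run. So I went round again with a mean nucleophile of 7.12 mM. That gave 2.61 mM h⁻¹, or 13.0 mM coupled in 5.0 h. My answers were 86.9% reacted and, with 27.3 mM of salt against 2.71 mM of free base, 95.9% free.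

The forecast gave 80% and 97.4%, differing from mine, and opened with “The base first frees almost all the nucleophile”.

The simulation gave 80.8% and 97.4%, lower than my conversion and higher than my free share.

The binding of acid set free by free base is the main reason for this conversion: without it, the flask reached 15.0% rather than 80.8%. In the flask as charged, at 5.00 h, 25.9 mM of salt against 4.10 mM of free base gives, through the split, 97.4% free. The neighbour charged with 1.20 equiv of free base, all else held, ended far from the forecast's numbers: its free base stood at 0.222% of its charge against 18.0 mM of salt, so the split gives 34.6% free, and 59.1% of its solid electrophile had reacted.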